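The data stem from a simulated flask from invented constants; scatter was added.

If every starting material that disappears takes exactly one partner with it, the two balances are a single balance, and the quantity to carry is the partner cover, the partner charge over the starting material charge 110 %. In the summer run the same ratio is 72.7 %, so on a count of one to one starting material, the limiting reagent, is charged in the smaller amount in the flask, whereas partner is charged in the smaller amount in the summer run.

the same everywhere: partner 40.7 mM; second reagent 44.4 mM
- summer: starting material 56 mM (fed, over 20 h); third reagent 74 mM; run made earlier; the fed solution adds 1.0 times the starting volume
- flask: starting material 37 mM (fed, over 20 h); third reagent 74.0 mM; the fed solution adds 1.0 times the starting volume; time 30 h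

summer run (percent of the starting material charged)

| time / h | target / % | starting material / % |
|---|---|---|
| 2.00 | 0.8 | 7.1 |
| 4.00 | 0 | 14.8 |
| 5.00 | 0.6 | 17.9 |
| 8.00 | 0.6 | 26.0 |
| 10.0 | 0.7 | 30.0 |

(readings scatter by 1 percentage point)

- percentages count the starting material that a species holds: one side product counts as two
- every charge counts on the volume at the start, and the solution that is fed holds the whole dose
- the numbers in the tables scatter with a standard deviation of 1 percentage point
- percentages count the whole charge, also what has not yet gone in

* target present at 30 h, in percent of the starting material charged
* starting material present at 30 h, in percent of the starting material charged
* side product present at 30 h, in percent of the starting material charged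
* intermediate A present at 30 h, in percent of the starting material charged

Take first the main step by itself, in which starting material meets partner and gives intermediate A. By 10.0 h the summer feed has delivered 50.0 % of the charge and 30.0 % is read as present, so by that reading 20.0 % has reacted, which on this step amounts to 27.5 % of the summer partner.

Now add the onward path from intermediate A to target, presumably through the second and third reagents. It leaves this balance as it stands, since it shifts material that has already passed the partner, and summer target reads 0.7 % at that hour, with a scatter of 1 percentage point.

Then add the side product, which holds two starting materials. If one of them arrives as free starting material, it passes no partner, and a gap opens: the fraction of starting material gone minus the cover times the fraction of partner gone. This gap is the turnover of that loss, and it lowers both starting material and target below what the first two processes leave. The reckoning here commits to that form and to a positive gap in the flask, not to a figure.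

The forecast gives 6 % target, 32 % starting material, 5 % side product and 57 % intermediate A, with the judgement: “Most of the reacted material stays as intermediate.”

The flask at 30 h holds 17.5 % target, 25.0 % starting material, 20.4 % side product and 30.7 % intermediate A.

    second reagent + intermediate A → intermediate B (k = 2.70 M⁻¹ h⁻¹)
    starting material + target → side product (k = 7.07 M⁻¹ h⁻¹)
    third reagent + intermediate B → target (k = 6.58 M⁻¹ h⁻¹)
    starting material + partner → intermediate A (k = 4.69 M⁻¹ h⁻¹)

In the flask 75.0 % of the starting material and 58.9 % of the partner are gone, so the cover accounts for 64.8 % and the gap is 10.2 %, which is the net turnover of the loss of starting material with target. That loss and the early hour of the reading are each a part of why flask target stands at 17.5 %: without the loss target reads 28.2 %, and ten times later it reads 54.3 %. In the neighbour flask, which has the same cover but 180 mM of second reagent, 20 % of the starting material and 43 % of the partner remain, so its gap is 18.0 %, and its side product, at twice that gap, reads 35.9 %.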